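**Retrosynthetic overview**
- The C8–C(CH3)2CH=CH2 bond is traced back to an aryl prenyl ether at O7. An ortho [3,3] shift delivers the tertiary terminus of the prenyl group to C8.
- The key disconnection is the O7–CH2 bond of that ether: site-selective etherification of kaempferol at O7 with prenyl bromide.
- Site selectivity comes from masking all four hydroxyls as acetates. Only the 7-acetate is cleaved under carbonate, so only O7 is alkylated.
- No ring is formed. The A, B and C rings are bought intact as kaempferol, and all chemistry is on the periphery.

Assumption: the target SMILES has no stereocentre, so "single enantiomer" is read as the achiral compound as drawn; kaempferol is taken as a cheap bulk commercial flavonol.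

**Step 1**
Reactants: 1 kaempferol; 2 acetic anhydride
Product: 3 kaempferol 3,5,7,4'-tetraacetate
Conditions: Ac2O (6 equiv), pyridine, 23 °C, 16 h
Reagents that add atoms: acetic anhydride (2), CC(=O)OC(C)=O
Why: Exhaustive pyridine-mediated O-acetylation (acyl transfer) esterifies all four hydroxyls, the chelated 5-OH included on prolonged reaction, and so converts the site-selection problem into a lability ranking among aryl acetates; no stereocentre is formed.

**Step 2**
Reactants: 3 kaempferol 3,5,7,4'-tetraacetate; 4 prenyl bromide
Product: 6 kaempferol 7-O-prenyl ether 3,5,4'-triacetate, via kaempferol 3,5,4'-triacetate 7-phenoxide 5 (not isolated)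
Conditions: prenyl bromide (1.3 equiv), K2CO3 (3 equiv), dry acetone, reflux, 8–12 h (stop at full conversion of 3); dil. HCl work-up
Reagents that add atoms: prenyl bromide (4), CC(C)=CCBr
Why: In this Jurd-type deacetylative Williamson etherification, carbonate cleaves only the 7-acetate (its phenoxide, para to the C4 carbonyl, is the best leaving group), and the unmasked 7-phenoxide is trapped by SN2 at the primary carbon of prenyl bromide while O3, O5 and O4' stay acetylated, so the linear prenyl ether forms at O7 only; no stereocentre is formed.

**Step 3**
Reactants: 6 kaempferol 7-O-prenyl ether 3,5,4'-triacetate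
Product: 9 target 8-(1,1-dimethylallyl)kaempferol, via kaempferol 7-O-prenyl ether tripotassium salt 7 (not isolated), via C8 ortho-dienone 8 (not isolated)
Conditions: KOMe (3.5 equiv), degassed MeOH (0.02 M), Ar, 23 °C, 30 min; then sealed tube, 120 °C, 3 h; then 1 M HCl to pH 4, 0 °C
Reagents that add atoms: none
Why: Proposed new method: methoxide transesterification strips the three acetates to the 3,5,4'-triphenoxide, in which the 5-oxide para to C8 makes the ortho-dienone of the [3,3] shift a delocalised β-diketonate (O5–C5–C6–C7–O7) and should lower the barrier of the aromatic Claisen rearrangement well below the ≥180 °C needed by the neutral ether, while the solvated 5-O–K+ pair flanking C6 and the C7–C8 bond fixation of the chromenone direct the bulky tertiary terminus to C8 and the phenoxide state of the product shuts down abnormal-Claisen and dihydrofuran-forming follow-up reactions; the closest known reaction types are the thermal aromatic Claisen rearrangement of flavonoid prenyl ethers and anion-accelerated [3,3] shifts (anionic oxy-Cope), and the racemic C8 centre of the transient dienone is erased on tautomerisation to the achiral target.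

**Compound list**
1 | kaempferol | O=c1c(O)c(-c2ccc(O)cc2)oc2cc(O)cc(O)c12 | starting material
2 | acetic anhydride | CC(=O)OC(C)=O | starting material
3 | kaempferol 3,5,7,4'-tetraacetate | CC(=O)Oc1ccc(cc1)-c1oc2cc(OC(C)=O)cc(OC(C)=O)c2c(=O)c1OC(C)=O | intermediate
4 | prenyl bromide (1-bromo-3-methylbut-2-ene) | CC(C)=CCBr | starting material
5 | kaempferol 3,5,4'-triacetate with free 7-OH (potassium 7-phenoxide in the flask) | CC(=O)Oc1ccc(cc1)-c1oc2cc(O)cc(OC(C)=O)c2c(=O)c1OC(C)=O | intermediate (not isolated)
6 | kaempferol 7-O-prenyl ether 3,5,4'-triacetate | CC(=O)Oc1ccc(cc1)-c1oc2cc(OCC=C(C)C)cc(OC(C)=O)c2c(=O)c1OC(C)=O | intermediate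
7 | kaempferol 7-O-prenyl ether (tripotassium phenoxide in the flask) | CC(C)=CCOc1cc(O)c2c(=O)c(O)c(-c3ccc(O)cc3)oc2c1 | intermediate (not isolated)
8 | C8 ortho-dienone, 5-hydroxy-8-(2-methylbut-3-en-2-yl)-8H-chromene-4,7-dione tautomer (racemic, transient, anionic in the flask) | C=CC(C)(C)C1C(=O)C=C(O)C2=C1OC(=C(O)C2=O)c1ccc(O)cc1 | intermediate (not isolated)
9 | 3,5,7-trihydroxy-2-(4-hydroxyphenyl)-8-(2-methylbut-3-en-2-yl)-4H-chromen-4-one, achiral | C=CC(C)(C)c1c(O)cc(O)c2c(=O)c(O)c(-c3ccc(O)cc3)oc12 | target

**Totals**
Total step count: 3. Longest linear sequence: 3.

**Steps most likely to fail, with fallbacks**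

Step 3 (the proposed new step). The risks are too little acceleration in methanol, a C6/C8 mixture, or prenyl transfer between phenoxides. The fallback uses known chemistry, sets out from 6 and comes back at 9. Compound 6 is heated in N,N-diethylaniline with acetic anhydride 2 and NaOAc at about 190 °C. This is the classical thermal aromatic Claisen rearrangement with in situ acetylation of the liberated 7-OH, which prevents cyclisation onto the new alkene. It gives 3,5,7,4'-tetra-O-acetyl-8-(1,1-dimethylallyl)kaempferol F1, which can be separated from any 6-isomer. Methanolysis with K2CO3 in MeOH at 23 °C then gives 9. This adds one step.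

Step 2. The risks are further cleavage and alkylation at the 4'-acetate, or slow unmasking of O7. The fallback sets out from 3 and comes back at 6, and separates unmasking from alkylation. Selective thiolysis of the 7-acetate of 3 with PhSH and imidazole in NMP at 0 °C gives 5, this time isolated as the free 7-phenol. Mitsunobu etherification of 5 with prenol (PPh3, DIAD, THF, 0 °C to 23 °C) under neutral conditions gives 6.

Step 1. The risk is low: incomplete acetylation of the chelated 5-OH, or coloured oxidation by-products. The fallback sets out from 1 and comes back at 7, and drops the masking altogether. Kaempferol 1 is converted to its monoanion with KOtBu (1.0 equiv) in DMF at 0 °C and alkylated with 4 (1.0 equiv). The 7-O-prenyl ether 7 is separated by chromatography from the 4'-O and 3-O isomers; expect a modest yield, which is acceptable because 1 is cheap. Isolated 7 then enters step 3 at the Claisen stage (KOMe, MeOH, 120 °C) and goes on to 9.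

**Further compounds**
F0 | step 1 | none | none
F0 | step 2 | none | none
F1 | step 3 | 3,5,7,4'-tetra-O-acetyl-8-(1,1-dimethylallyl)kaempferol | C=CC(C)(C)c1c(OC(C)=O)cc(OC(C)=O)c2c(=O)c(OC(C)=O)c(-c3ccc(OC(C)=O)cc3)oc12
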